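**Retrosynthetic overview** (neolignan numbering: C7 = carbinol carbon, C8 = ether methine, C9 = methyl)
- The target is the erythro-(7S,8R) 8-O-4′ neolignan. Both benzene rings are bought, so no ring is formed anywhere in the route, and the last operation only takes a side-chain ester to CH2OH.
- Key disconnection: the C7–aryl bond to the 3,4,5-trimethoxyphenyl ring is cut together with C7–C8. C7(H)(OH) goes back to CO + H2, the ring to an aryltitanium, and C8–C9 to the O–CH=CH2 group of an achiral guaiacyl vinyl ether (four components, one flask).
- Enabling feature: C8 carries the guaiacyl ether oxygen, one H and the C9 methyl, so O–C8H(CH3)–C7 is the Markovnikov H/CHO adduct of an aryl vinyl ether. That oxygen first steers Rh to C8 (branched aldehyde) and then acts as the polar Felkin–Anh substituent that guides the trimethoxyphenyl ring onto C7 (erythro).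
- The vinyl ether comes from methyl dihydroferulate by Ir-catalysed vinyl transfer, and the aryltitanium from 5-bromo-1,2,3-trimethoxybenzene.

Key step: step 3

Assumption: the sense of induction of the BisDiazaphos ligand on the aryl vinyl ether is taken to follow that on vinyl esters; both antipodes of the ligand are accessible, and the one that gives the (R)-aldehyde is meant throughout.

Step 1
Reactants: 1 methyl 3-(4-hydroxy-3-methoxyphenyl)propanoate (methyl dihydroferulate)
Product: 2 methyl 3-[4-(ethenyloxy)-3-methoxyphenyl]propanoate
Conditions: [Ir(cod)Cl]2 (1 mol %), Na2CO3 (0.6 equiv), vinyl acetate (3 equiv), toluene, 100 °C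
Reagents that add atoms: vinyl acetate, C=COC(C)=O
Why: In this Ir-catalysed transfer vinylation the iridium phenoxide adds across vinyl acetate and β-acetoxy elimination releases the aryl vinyl ether, a reaction type well established for electron-rich phenols, and the methyl ester is inert to Na2CO3 in dry toluene.

Step 2
Reactants: 3 5-bromo-1,2,3-trimethoxybenzene
Product: 5 triisopropoxy(3,4,5-trimethoxyphenyl)titanium, via aryllithium 4 (not isolated)
Conditions: n-BuLi (1.0 equiv), THF, −78 °C; ClTi(OiPr)3 (1.0 equiv), −78 → 0 °C; solution used directly in step 3
Reagents that add atoms: chlorotitanium triisopropoxide, CC(C)O[Ti](Cl)(OC(C)C)OC(C)C; n-butyllithium, [Li]CCCC (supplies the lithium of 4 only)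
Why: Bromine–lithium exchange followed by transmetalation to ClTi(OiPr)3 is the standard entry to aryltitanium triisopropoxides, which are thermally stable, non-basic and aldehyde-selective.

Step 3
Reactants: 2 methyl 3-[4-(ethenyloxy)-3-methoxyphenyl]propanoate; 5 triisopropoxy(3,4,5-trimethoxyphenyl)titanium
Product: 7 methyl 3-(4-{[(1S,2R)-1-hydroxy-1-(3,4,5-trimethoxyphenyl)propan-2-yl]oxy}-3-methoxyphenyl)propanoate, via (R)-aldehyde 6 (not isolated)
Conditions: Rh(acac)(CO)2 (0.5 mol %), BisDiazaphos (0.6 mol %), CO/H2 (1:1, 10 bar), THF, 45 °C; vent, Ar purge; then 5 (1.5 equiv, THF), −78 → −20 °C; aq NH4Cl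
Reagents that add atoms: carbon monoxide, [C-]#[O+] (dihydrogen, [H][H], supplies hydrogen only)
Why: Proposed new method: the hydridorhodium catalyst adds to the vinyl ether of 2 with Rh on the oxygen-bearing carbon, CO insertion and hydrogenolysis release the branched aldehyde 6, and after venting the aryl group of 5 moves from titanium to the titanium-bound formyl carbon through a four-centre transition state, so that the C7–C8 bond, the C7–aryl bond, the carbinol oxygen and both stereocentres come from four components (2, CO, H2, 5) in one flask. The closest known reaction types are the Rh-catalysed asymmetric hydroformylation of vinyl esters and aryl vinyl ethers, one-pot hydroformylation/carbonyl-addition sequences (Wittig olefination, crotylboration, Rh-catalysed arylboronic acid addition) and the non-chelation addition of RTi(OiPr)3 reagents to α-alkoxy aldehydes; new is their merger with an aryltitanium on an aryl vinyl ether. No ring is closed. C8 (R) is set by the chiral bis(diazaphospholane) ligand, which selects the alkene face in the hydride-insertion step, and C7 (S) by 1,2-induction from C8 under the polar Felkin–Anh model: the C8–O bond stands anti to the incoming aryl group, which passes the C8 hydrogen rather than the methyl group and reaches the Si face of the formyl group, which gives the erythro (anti) relation. The step needs branched regioselectivity (secured by the ether oxygen on the alkene, which stabilises the α-oxygenated alkylrhodium), absence of chelation (weakly Lewis acidic Ti(OiPr)3 centre, poorly basic aryl ether oxygen), integrity of the labile C8–H (neutral medium, no isolation, non-basic 5, low temperature) and attack on the aldehyde in the presence of the methyl ester (organotitanium triisopropoxides leave esters untouched at this temperature). The phosphorus atoms of the ligand carry only carbon substituents, so traces of phenol set free by β-aryloxide loss from the minor linear alkylrhodium cannot solvolyse it.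

Step 4
Reactants: 7 methyl 3-(4-{[(1S,2R)-1-hydroxy-1-(3,4,5-trimethoxyphenyl)propan-2-yl]oxy}-3-methoxyphenyl)propanoate
Product: 8 (1S,2R)-2-[4-(3-hydroxypropyl)-2-methoxyphenoxy]-1-(3,4,5-trimethoxyphenyl)propan-1-ol
Conditions: LiAlH4, THF, 0 °C; H2O/aq NaOH work-up
Reagents that add atoms: none
Why: Ester reduction with LiAlH4 touches neither the aryl ethers nor the two stereocentres (the carbinol is merely carried as its aluminium alkoxide), so 7 should be converted into the target without stereochemical change.

**Compound list**
1 | methyl 3-(4-hydroxy-3-methoxyphenyl)propanoate | COC(=O)CCc1ccc(O)c(OC)c1 | starting material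
2 | methyl 3-[4-(ethenyloxy)-3-methoxyphenyl]propanoate | COC(=O)CCc1ccc(OC=C)c(OC)c1 | intermediate
3 | 5-bromo-1,2,3-trimethoxybenzene | COc1cc(Br)cc(OC)c1OC | starting material
4 | (3,4,5-trimethoxyphenyl)lithium | [Li]c1cc(OC)c(OC)c(OC)c1 | intermediate
5 | triisopropoxy(3,4,5-trimethoxyphenyl)titanium | COc1cc([Ti](OC(C)C)(OC(C)C)OC(C)C)cc(OC)c1OC | intermediate
6 | methyl 3-(3-methoxy-4-{[(2R)-1-oxopropan-2-yl]oxy}phenyl)propanoate | COC(=O)CCc1ccc(O[C@H](C)C=O)c(OC)c1 | intermediate
7 | methyl 3-(4-{[(1S,2R)-1-hydroxy-1-(3,4,5-trimethoxyphenyl)propan-2-yl]oxy}-3-methoxyphenyl)propanoate | COC(=O)CCc1ccc(O[C@H](C)[C@@H](O)c2cc(OC)c(OC)c(OC)c2)c(OC)c1 | intermediate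
8 | (1S,2R)-2-[4-(3-hydroxypropyl)-2-methoxyphenoxy]-1-(3,4,5-trimethoxyphenyl)propan-1-ol | COc1cc(CCCO)ccc1O[C@H](C)[C@@H](O)c1cc(OC)c(OC)c(OC)c1 | target

Total step count: 4. Longest linear sequence: 3 (steps 1, 3, 4).

**Steps most likely to fail**

1) Step 3 (labelled step).
- What may go wrong: incomplete discrimination of the alkene faces, catalyst decay through β-aryloxide loss from the linear alkylrhodium in the hydroformylation stage, or carry-over of CO into the aryl-transfer stage.
- The fallback uses known chemistry and takes C8 from the chiral pool. It sets out from 1.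
- Mitsunobu etherification (PPh3, DIAD, THF) with commercial (S)-1-(tert-butyldimethylsilyloxy)propan-2-ol inverts the carbinol centre. It should give methyl 3-(4-{[(2R)-1-(tert-butyldimethylsilyloxy)propan-2-yl]oxy}-3-methoxyphenyl)propanoate F1.
- Buffered fluoride (TBAF/AcOH, THF) frees methyl 3-(4-{[(2R)-1-hydroxypropan-2-yl]oxy}-3-methoxyphenyl)propanoate F2.
- NaHCO3-buffered Dess–Martin oxidation gives 6, where the fallback comes back to the route. Crude 6 is treated at once with 5 as in the second stage of step 3, a plain non-chelation organotitanium addition, to give 7.

2) Step 1.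
- What may go wrong: competing O-acetylation of the phenol by vinyl acetate, and slow vinyl transfer to the ortho-methoxy-substituted phenoxide.
- The fallback replaces vinyl transfer by an oxidative copper coupling of Chan–Lam type. It sets out from 1 and comes back at 2.
- Conditions: Cu(OAc)2, pyridine and the 2,4,6-trivinylcyclotriboroxane–pyridine complex in CH2Cl2 under air at room temperature. No new isolated compound is made.

3) Step 2.
- What may go wrong: incomplete lithium-to-titanium exchange, or reductive biaryl formation at titanium. Either leaves basic aryllithium that would enolise the aldehyde and attack the ester in step 3.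
- The fallback gives up the stoichiometric aryl-metal for catalytic aryl transfer. It sets out from 3 (through 4).
- Quenching 4 with B(OiPr)3 followed by dilute HCl gives 3,4,5-trimethoxyphenylboronic acid F3, which can also be bought.
- After the hydroformylation stage and venting, F3 is added with Rh(acac)(coe)2/PtBu3 in DME–H2O at room temperature. This is the known Rh(I)-catalysed 1,2-addition of arylboronic acids to aldehydes, which is neutral and ester-tolerant.
- The fallback comes back to the route at 7.

**Further compounds**
F1 | step 3 | methyl 3-(4-{[(2R)-1-(tert-butyldimethylsilyloxy)propan-2-yl]oxy}-3-methoxyphenyl)propanoate | COC(=O)CCc1ccc(O[C@H](C)CO[Si](C)(C)C(C)(C)C)c(OC)c1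
F2 | step 3 | methyl 3-(4-{[(2R)-1-hydroxypropan-2-yl]oxy}-3-methoxyphenyl)propanoate | COC(=O)CCc1ccc(O[C@H](C)CO)c(OC)c1
F0 | step 1 | none | none
F3 | step 2 | 3,4,5-trimethoxyphenylboronic acid | COc1cc(B(O)O)cc(OC)c1OC
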